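## Analysis of the target

The target 20 is a fully substituted oxolane (ring A: O1, C2 bearing 4-hydroxyphenyl, C3 bearing the 2,4-dihydroxybenzoyl group with ketone carbon C6, C4 bearing the hydroxy(4-hydroxyphenyl)methyl group with carbinol carbon C7, and C5 bearing 2,4-dihydroxyphenyl); ring B is the second lactone ring C3–C6–O–C7–C4 that appears in the intermediates. It has five stereocentres, all R (C2, C3, C4, C5, C7): on the ring the substituents at C3, C4 and C5 are mutually cis and the C2 aryl group is trans to the C3 aroyl group. C3 is α to the ketone and β to the ring oxygen, so base can epimerise it or open ring A by retro-oxa-Michael elimination. C5 and C7 are benzylic C–O centres para (C5 also ortho) to oxygen, so acid can ionise them, and C5 holds its aryl group in the less stable cis position. If C5 and C6 were ever ketones at the same time they would form a 1,4-diketone, a furan precursor, and the six phenols need protection that comes off under neutral conditions. The synthesis is hard because of the contiguous cis triad C3–C4–C5 next to an exocyclic centre, and because C5 and C6 carry the same aryl group and must be told apart. The strategy rests on one feature: C6 and C7 sit cis on C3 and C4 and, once the C7 oxygen is acylated by C6, are separated by a single oxygen, so the pair is a cyclobutanone C6–C7 bond plus one inserted oxygen. The resulting bis-lactone is C2-symmetric, so C5 and C6 are equivalent until one of them is touched.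

## Retrosynthetic reasoning

**20 to 19.** The six O–benzyl bonds are cut last. Benzyl is chosen because hydrogenolysis is neutral; after the ketone exists nothing may be basic (C3) or acidic (C5, C7).

**19 to 17 and 18.** The C6–aryl bond is cut. The ketone and the free C7 hydroxyl come from one group, the ring B lactone of 17: addition of aryllithium 18 (from bromide 14, made from 13) to C6 forms the ketone and releases C7–OH in the same event. Keeping ring B closed until then means C7–O needs no protecting group, and C6 is never a ketone while C5 is at the ketone level. The lithium reagent is chosen because this addition must run cold enough for the tetrahedral adduct to survive until the quench.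

**17 to 16 to 12 and 15.** The C5–H and C5–aryl bonds are cut, tracing C5 to a lactone carbonyl. The order is aryl first (arylmagnesium bromide 15, also made from 14, gives lactol 16), then hydride. The small nucleophile enters the bicyclic oxocarbenium ion from the convex face, anti to the C4–C7 bond, which leaves the aryl group cis to the C4 substituent; adding the aryl group last would place it trans. The precursor is dilactone 12, whose carbonyls C5 and C6 are exchanged by the C2 axis, so a single addition can give only one compound. The milder magnesium reagent is chosen for this mono-addition.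

**12 to 11.** The O–C7 bond of ring B is cut, removing the oxygen between C6 and C7 to give cyclobutanone 11. Forward, a peracid must move the benzylic carbon C7 rather than the ring-fusion carbon C3, with retention at C7.

**11 to 9 and 10.** The C7–aryl bond is cut to the parent cyclobutanone 9 and aryl bromide 10. The aryl group is added after the ring exists so that it can reach the exo position by enolisation, and so that it directs the later oxygen insertion.

**9 to 8 to 6 and 7.** After ketal removal, the C3–C6 and C4–C7 bonds are cut together: a [2+2] photocycloaddition of butenolide 6 with ketene acetal 7. This is the only disconnection that delivers a carboxyl-level carbon (C6) and a carbinol-level carbon (C7) cis to each other across C3/C4, on the face away from the C2 aryl. The forward reaction must be head-to-tail (acetal carbon on C3) and anti to the aryl group.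

**6 to 4 to 1 and 2.** The lactone C–O bond and the C2–alkyne bond are cut. Catalytic asymmetric alkynylation of aldehyde 1 with propiolate 2 sets C2, the only centre made under reagent control; cis-semihydrogenation and lactonisation follow.

## Alternatives that were turned down

**Alternative 1: oxidative β–β dimerisation of a cinnamic acid.**
- Disconnection: C3–C4 together with both lactone C–O bonds (O1–C2 and O–C7), reducing dilactone A2 to two molecules of (E)-4-hydroxycinnamic acid A1.
- Forward key step: one-electron oxidation of A1 gives phenoxyl radicals that couple at their β-carbons; the two quinone-methide termini of the dimer are trapped by the carboxyl groups, closing both lactones to A2, the free-phenol counterpart of 12.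
- For it: one step from a cheap achiral acid, no protecting groups, and the exo,exo relative configuration arises by itself. On step count it is clearly stronger, since the chosen route needs six steps to reach the same dilactone stage.
- Against it: an achiral radical coupling gives the racemate, and the target is wanted as one enantiomer, so half the material is lost to resolution. The unhindered radical from A1 also couples through its ring positions and oxygen, so the β–β mode is not clean. The phenols must then be protected before organometallic chemistry.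
- Comparison: the chosen route offers absolute configuration from one catalytic step and bond formation with defined regiochemistry, in place of brevity.

**Alternative 2: radical cyclisation of a haloacetal onto a silyl enol ether.**
- Disconnection: the ring bond C3–C4, with the C5–aryl bond left for later.
- Forward key step: a C4 radical from a bromoacetal adds 5-exo to C3 of an aryl silyl enol ether; the α-silyloxybenzyl radical at C6 takes up bromine and collapses to the ketone, giving 5-ethoxy-oxolane A3.
- For it: the C6 ketone and C7 carbinol are in place and differentiated from the start, so no symmetric intermediate must be mono-functionalised. On that point it is stronger than the chosen route. The conditions are neutral, and a chair-like transition state favours 2,3-trans/3,4-cis.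
- Against it: the cyclisation substrate needs two separately made stereocentres (C2 and C7) and a mixed acetal, so it is longer before the key step. Atom transfer to a stabilised, electron-rich benzylic radical is a poor chain step. C5 must then be arylated at the acetal carbon, where the aryl nucleophile enters anti to the C4 substituent and gives the 4,5-trans epimer, the wrong one, under Lewis acid and next to a ketone.
- Comparison: the chosen route sets C5 with hydride as the incoming group, which leaves the aryl cis, and takes the C3/C4 relation from a ring fusion, not from a transition-state preference.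

**Alternative 3: two-directional double aldol.**
- Disconnection: C2–C3 and C4–C7, both aldol bonds, from 1,4-diketone A4 and two molecules of aldehyde A5 (the same compound as 1).
- Forward key step: double enolisation of A4 to the bis(Z-boron enolate) and two syn-aldol additions to A5 give the C2-symmetric bis-aldol A6; one carbinol would then close on the distal ketone and the lactol be reduced.
- For it: it is the most convergent plan, with all four aryl groups and the whole carbon skeleton assembled in one step, and its C2 symmetry makes the two possible ring closures identical. On convergence and step count it is stronger.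
- Against it: four stereocentres are set at once. Syn selectivity within each aldol is dependable, but the relation between the two halves (C3 against C4) and the absolute sense need reagent control twice, the second time on an aldolate that already carries two centres. A6 is both a bis(β-hydroxy ketone) and a 1,4-diketone, so retro-aldol, dehydration and furan formation threaten under the Lewis acid needed for reductive etherification, and C3/C4 stay epimerisable.
- Comparison: the chosen route never has C5 and C6 as ketones together and fixes C3/C4 cis by geometry.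

Key step: step 3

Assumption: the (R,R)-ProPhenol/Me2Zn catalyst is taken to deliver the (4S)-alcohol 4 from an aryl aldehyde; if the sense of induction is the opposite, the (S,S)-ligand is used without other change.

Assumption: 19 and 20 are taken to exist as the open γ-hydroxy ketones (the ortho oxygen and aryl conjugation stabilise the ketone) and not as their cyclic hemiketals.

## Route

Step 1
Reactants: 1 4-(benzyloxy)benzaldehyde; 2 ethyl propiolate
Product: 4 ethyl (4S)-4-[4-(benzyloxy)phenyl]-4-hydroxybut-2-ynoate, via methylzinc acetylide 3 (not isolated)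
Conditions: 2 (3 equiv), Me2Zn (3 equiv), (R,R)-ProPhenol (10 mol%), Ph3P=O (20 mol%), toluene, 0 to 4 °C; aq. NH4Cl
Reagents that add atoms: none
Why: Catalytic asymmetric alkynylation of an aldehyde: Me2Zn deprotonates 2 to the zinc acetylide 3, and the dinuclear zinc catalyst formed in situ from Me2Zn and ProPhenol binds aldehyde and acetylide and delivers the alkynyl group to one carbonyl face, setting the carbinol centre that becomes C2; aryl aldehydes and propiolate donors are usual substrates for this reaction.

Step 2
Reactants: 4 ethyl (4S)-4-[4-(benzyloxy)phenyl]-4-hydroxybut-2-ynoate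
Product: 6 (5R)-5-[4-(benzyloxy)phenyl]furan-2(5H)-one, via Z-hydroxy enoate 5 (not isolated)
Conditions: H2 (1 atm), Pd/CaCO3 poisoned with Pb(OAc)2, EtOAc, rt; then SiO2, CH2Cl2, rt
Reagents that add atoms: none
Why: Syn addition of hydrogen on the poisoned palladium surface (cis-semihydrogenation) gives the Z-enoate 5, whose hydroxyl and ester are held together and lactonise with loss of ethanol; amine base is left out because the C2 hydrogen of 6 is benzylic and vinylogously acidic, and strong acid is avoided because the C2–O bond can ionise, so C2 is not touched (the descriptor changes from S to R only through ligand priorities).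

Step 3
Reactants: 6 (5R)-5-[4-(benzyloxy)phenyl]furan-2(5H)-one; 7 1,1-diethoxyethene
Product: 8 (1S,4R,5R)-4-[4-(benzyloxy)phenyl]-6,6-diethoxy-3-oxabicyclo[3.2.0]heptan-2-one
Conditions: hν (medium-pressure Hg lamp, Pyrex filter, λ > 290 nm), 7 (10 equiv), degassed Et2O, −20 °C
Reagents that add atoms: none
Why: Excitation and intersystem crossing give the triplet butenolide, which adds stepwise to the electron-rich alkene: bonding of the α-carbon C4 to the unsubstituted terminus C7 gives a triplet 1,4-biradical with radical centres at C3 and at the dialkoxy-substituted C6, and after spin inversion C3 and C6 combine, while the isomeric biradical from β-bonding is expected largely to revert to the components. The closest known reaction type is the [2+2] photocycloaddition of 2(5H)-furanones and cyclic enones with ketene acetals, which gives head-to-tail adducts (acetal carbon on the β-carbon) on the face anti to a γ-substituent. One ring is closed, the cyclobutane C3–C6–C7–C4, by radical–radical combination within the 1,4-biradical, a two-bond annulation across C3=C4. C3 and C4 become stereocentres: their cis relation is dictated by the four/five ring fusion, which cannot be trans, and their relation to C2 is controlled by the aryl group on C2, which blocks one face of the planar lactone so that both bonds form on the other face; a biradical formed on the hindered face would have to close C3–C6 beside the aryl group and should revert instead. The step needs head-to-tail orientation, secured by the polarity match of the excited enone with the 1,1-dialkoxyalkene, and anti facial selectivity, secured by the aryl group directly on C2. A large excess of 7, low temperature and Pyrex-filtered light are used so that bimolecular trapping outruns unimolecular photochemistry of the γ-aryl lactone and the alkoxyarene is not excited directly; 7 is kept free of acid to prevent polymerisation.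

Step 4
Reactants: 8 (1S,4R,5R)-4-[4-(benzyloxy)phenyl]-6,6-diethoxy-3-oxabicyclo[3.2.0]heptan-2-one
Product: 9 (1S,4R,5R)-4-[4-(benzyloxy)phenyl]-3-oxabicyclo[3.2.0]heptane-2,6-dione
Conditions: 1 M aq. HCl, THF, rt
Reagents that add atoms: water, O
Why: Acid-catalysed ketal hydrolysis; the γ-lactone and the aryl benzyl ether tolerate dilute aqueous acid, and C3/C4 cannot epimerise because cis is the only accessible fusion of the four/five system.

Step 5
Reactants: 9 (1S,4R,5R)-4-[4-(benzyloxy)phenyl]-3-oxabicyclo[3.2.0]heptane-2,6-dione; 10 1-(benzyloxy)-4-bromobenzene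
Product: 11 (1S,4R,5R,7R)-4,7-bis[4-(benzyloxy)phenyl]-3-oxabicyclo[3.2.0]heptane-2,6-dione
Conditions: Pd2(dba)3 (2.5 mol%), Xantphos (6 mol%), K3PO4 (2.5 equiv), toluene, 80 °C; then DBU (10 mol%), CH2Cl2, rt
Reagents that add atoms: none
Why: Palladium-catalysed ketone α-arylation (Buchwald–Hartwig-type enolate arylation): oxidative addition of 10 to zerovalent palladium, enolate formation at C7 (enolisation toward the ring-fusion carbon C3 would create a strained bicyclic cyclobutene) and C–C reductive elimination, with the weak base K3PO4 chosen to spare the lactone. C7 is set under thermodynamic control: the α-aryl ketone equilibrates through its enolate (DBU) to the exo isomer, aryl on the convex face and trans to the C4–C5 bond.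

Step 6
Reactants: 11 (1S,4R,5R,7R)-4,7-bis[4-(benzyloxy)phenyl]-3-oxabicyclo[3.2.0]heptane-2,6-dione
Product: 12 (1R,2R,5R,6R)-2,6-bis[4-(benzyloxy)phenyl]-3,7-dioxabicyclo[3.3.0]octane-4,8-dione
Conditions: mCPBA (1.3 equiv), CH2Cl2, 0 °C to rt
Reagents that add atoms: mCPBA (3-chloroperoxybenzoic acid), OOC(=O)c1cccc(Cl)c1
Why: Baeyer–Villiger oxidation; ring strain makes the cyclobutanone by far the most reactive group, and in the Criegee intermediate the 4-alkoxybenzylic carbon C7 should migrate in preference to C3, which is deactivated by the β-acyloxy group on C2. Migration occurs with retention, so the exo aryl is carried into the C2-symmetric dilactone.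

Step 7
Reactants: 13 4-bromoresorcinol
Product: 14 2,4-bis(benzyloxy)-1-bromobenzene
Conditions: BnBr (2.3 equiv), K2CO3 (3 equiv), DMF, 50 °C
Reagents that add atoms: benzyl bromide, BrCc1ccccc1
Why: Williamson ether synthesis on both phenoxides; the aryl bromide is inert to these conditions.

Step 8
Reactants: 12 (1R,2R,5R,6R)-2,6-bis[4-(benzyloxy)phenyl]-3,7-dioxabicyclo[3.3.0]octane-4,8-dione; 14 2,4-bis(benzyloxy)-1-bromobenzene
Product: 16 (1R,4R,5R,8R)-6-[2,4-bis(benzyloxy)phenyl]-4,8-bis[4-(benzyloxy)phenyl]-6-hydroxy-3,7-dioxabicyclo[3.3.0]octan-2-one (both C6 epimers), via arylmagnesium bromide 15 (not isolated)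
Conditions: 14 (0.95 equiv), Mg turnings (1.5 equiv), LiCl (1.0 equiv), THF, rt; decanted solution added slowly to 12, THF, −40 to −20 °C; AcOH, −40 °C
Reagents that add atoms: none
Why: Magnesium insertion into the C–Br bond of 14, accelerated by LiCl, gives the Grignard reagent 15, which adds once to a lactone carbonyl and rests as the cyclic magnesium hemiketal alkoxide until the quench (Grignard addition to a lactone stopped at the lactol, as in aryl C-glycoside synthesis from lactones). Because 12 is C2-symmetric its carbonyls C5 and C6 are homotopic, so one mono-adduct results whichever is attacked. Slow addition of slightly less than one equivalent of the mild magnesium reagent to an excess of 12, and loss of the activating β-acyloxy group after the first addition, are relied on to limit double addition.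

Step 9
Reactants: 16 (1R,4R,5R,8R)-6-[2,4-bis(benzyloxy)phenyl]-4,8-bis[4-(benzyloxy)phenyl]-6-hydroxy-3,7-dioxabicyclo[3.3.0]octan-2-one
Product: 17 (1R,4R,5S,6R,8R)-6-[2,4-bis(benzyloxy)phenyl]-4,8-bis[4-(benzyloxy)phenyl]-3,7-dioxabicyclo[3.3.0]octan-2-one
Conditions: Et3SiH (3 equiv), BF3·OEt2 (1.5 equiv), CH2Cl2, −78 °C; Et3N, −78 °C
Reagents that add atoms: none
Why: Ionic hydrogenation of a lactol: the Lewis acid ionises the hemiketal to an aryl-stabilised oxocarbenium ion and the silane transfers hydride to the convex face of the cis-fused bicycle, anti to the C4–C7 bond, so the aryl group is left on the concave face, cis to the C4 substituent, which sets C5. Ring B is still a lactone, so no 1,4-diketone can divert the cation to a furan; the low temperature and cold basic quench guard against epimerisation of the cis aryl ether by reversible C5–O ionisation.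

Step 10
Reactants: 17 (1R,4R,5S,6R,8R)-6-[2,4-bis(benzyloxy)phenyl]-4,8-bis[4-(benzyloxy)phenyl]-3,7-dioxabicyclo[3.3.0]octan-2-one; 14 2,4-bis(benzyloxy)-1-bromobenzene
Product: 19 [(2R,3R,4R,5R)-5-[2,4-bis(benzyloxy)phenyl]-2-[4-(benzyloxy)phenyl]-4-{(R)-[4-(benzyloxy)phenyl](hydroxy)methyl}oxolan-3-yl][2,4-bis(benzyloxy)phenyl]methanone, via aryllithium 18 (not isolated)
Conditions: 14 (1.3 equiv), n-BuLi (1.3 equiv), THF, −78 °C; then 17, THF, −78 °C; AcOH, −78 °C
Reagents that add atoms: none
Why: Bromine–lithium exchange on 14 gives aryllithium 18, preferred here to the Grignard reagent because it adds to the lactone at −78 °C, where the tetrahedral lithium alkoxide, supported by the ortho-benzyloxy group, persists until the quench (acyl substitution of a lactone by an organolithium). On protonation the adduct collapses to the aryl ketone at C6 and frees the C7 hydroxyl in the same event. The cold acidic quench avoids enolisation at C3, so no stereocentre is changed.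

Step 11
Reactants: 19 [(2R,3R,4R,5R)-5-[2,4-bis(benzyloxy)phenyl]-2-[4-(benzyloxy)phenyl]-4-{(R)-[4-(benzyloxy)phenyl](hydroxy)methyl}oxolan-3-yl][2,4-bis(benzyloxy)phenyl]methanone
Product: 20 (2,4-dihydroxyphenyl)[(2R,3R,4R,5R)-5-(2,4-dihydroxyphenyl)-4-[(R)-hydroxy(4-hydroxyphenyl)methyl]-2-(4-hydroxyphenyl)oxolan-3-yl]methanone
Conditions: H2 (1 atm), Pd/C (10 wt% Pd), EtOAc–MeOH, rt, stopped after uptake of six equivalents
Reagents that add atoms: none
Why: Hydrogenolysis of the six aryl benzyl ethers on palladium under neutral conditions; aryl benzyl ethers cleave faster than the benzylic alcohol, the ring C–O bonds or the aryl ketone, and neither acid nor base reaches C3, C5 or C7.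

## Compound list

1 | 4-(benzyloxy)benzaldehyde | O=Cc1ccc(OCc2ccccc2)cc1 | starting material
2 | ethyl propiolate | C#CC(=O)OCC | starting material
3 | ethyl 3-(methylzincio)prop-2-ynoate | CCOC(=O)C#C[Zn]C | intermediate (not isolated)
4 | ethyl (4S)-4-[4-(benzyloxy)phenyl]-4-hydroxybut-2-ynoate | CCOC(=O)C#C[C@@H](O)c1ccc(OCc2ccccc2)cc1 | intermediate
5 | ethyl (2Z,4R)-4-[4-(benzyloxy)phenyl]-4-hydroxybut-2-enoate | CCOC(=O)/C=C\[C@@H](O)c1ccc(OCc2ccccc2)cc1 | intermediate (not isolated)
6 | (5R)-5-[4-(benzyloxy)phenyl]furan-2(5H)-one | O=C1C=C[C@@H](O1)c1ccc(OCc2ccccc2)cc1 | intermediate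
7 | 1,1-diethoxyethene | C=C(OCC)OCC | starting material
8 | (1S,4R,5R)-4-[4-(benzyloxy)phenyl]-6,6-diethoxy-3-oxabicyclo[3.2.0]heptan-2-one | CCOC3(OCC)[C@@H]1[C@H](C3)C(=O)O[C@H]1c1ccc(OCc2ccccc2)cc1 | intermediate
9 | (1S,4R,5R)-4-[4-(benzyloxy)phenyl]-3-oxabicyclo[3.2.0]heptane-2,6-dione | O=C3[C@@H]1[C@H](C3)C(=O)O[C@H]1c1ccc(OCc2ccccc2)cc1 | intermediate
10 | 1-(benzyloxy)-4-bromobenzene | Brc1ccc(OCc2ccccc2)cc1 | starting material
11 | (1S,4R,5R,7R)-4,7-bis[4-(benzyloxy)phenyl]-3-oxabicyclo[3.2.0]heptane-2,6-dione | O=C3[C@@H]1[C@H]([C@@H]3c4ccc(OCc5ccccc5)cc4)C(=O)O[C@H]1c6ccc(OCc7ccccc7)cc6 | intermediate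
12 | (1R,2R,5R,6R)-2,6-bis[4-(benzyloxy)phenyl]-3,7-dioxabicyclo[3.3.0]octane-4,8-dione | O=C3[C@@H]1[C@H]([C@@H](O3)c4ccc(OCc5ccccc5)cc4)C(=O)O[C@H]1c6ccc(OCc7ccccc7)cc6 | intermediate
13 | 4-bromoresorcinol | Oc1ccc(Br)c(O)c1 | starting material
14 | 2,4-bis(benzyloxy)-1-bromobenzene | Brc1ccc(OCc2ccccc2)cc1OCc1ccccc1 | intermediate
15 | [2,4-bis(benzyloxy)phenyl]magnesium bromide (LiCl-complexed solution in THF) | Br[Mg]c1ccc(OCc2ccccc2)cc1OCc1ccccc1 | intermediate (not isolated)
16 | (1R,4R,5R,8R)-6-[2,4-bis(benzyloxy)phenyl]-4,8-bis[4-(benzyloxy)phenyl]-6-hydroxy-3,7-dioxabicyclo[3.3.0]octan-2-one (C6 epimers) | O=C3[C@@H]1[C@H]([C@@H](O3)c4ccc(OCc5ccccc5)cc4)C(O)(c4ccc(OCc5ccccc5)cc4OCc4ccccc4)O[C@H]1c6ccc(OCc7ccccc7)cc6 | intermediate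
17 | (1R,4R,5S,6R,8R)-6-[2,4-bis(benzyloxy)phenyl]-4,8-bis[4-(benzyloxy)phenyl]-3,7-dioxabicyclo[3.3.0]octan-2-one | O=C3[C@@H]1[C@H]([C@@H](O3)c4ccc(OCc5ccccc5)cc4)[C@H](c4ccc(OCc5ccccc5)cc4OCc4ccccc4)O[C@H]1c6ccc(OCc7ccccc7)cc6 | intermediate
18 | [2,4-bis(benzyloxy)phenyl]lithium | [Li]c1ccc(OCc2ccccc2)cc1OCc1ccccc1 | intermediate (not isolated)
19 | [(2R,3R,4R,5R)-5-[2,4-bis(benzyloxy)phenyl]-2-[4-(benzyloxy)phenyl]-4-{(R)-[4-(benzyloxy)phenyl](hydroxy)methyl}oxolan-3-yl][2,4-bis(benzyloxy)phenyl]methanone | O=C(c2ccc(OCc3ccccc3)cc2OCc2ccccc2)[C@@H]1[C@H]([C@@H](O)c4ccc(OCc5ccccc5)cc4)[C@H](c4ccc(OCc5ccccc5)cc4OCc4ccccc4)O[C@H]1c6ccc(OCc7ccccc7)cc6 | intermediate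
20 | (2,4-dihydroxyphenyl)[(2R,3R,4R,5R)-5-(2,4-dihydroxyphenyl)-4-[(R)-hydroxy(4-hydroxyphenyl)methyl]-2-(4-hydroxyphenyl)oxolan-3-yl]methanone | O=C(c1ccc(O)cc1O)[C@@H]1[C@H]([C@@H](O)c2ccc(O)cc2)[C@H](c2ccc(O)cc2O)O[C@H]1c1ccc(O)cc1 | target

## Step count and least certain steps

Total: 11 steps. Longest linear sequence: 10 steps (1 to 20 through steps 1–6 and 8–11); step 7 is a one-step branch.

**Step 3 (key step).** Facial discrimination may be incomplete; the γ-aryl lactone may undergo unimolecular photochemistry (aryl migration, racemising C2–O cleavage) or triplet quenching by the alkoxyarene; some head-to-head orientation or polymerisation of 7 may occur. Fallback, a ground-state tandem conjugate addition–aldol setting out from 6: tris(methylsulfanyl)methyllithium adds to C3 anti to the aryl group and the lactone enolate is trapped at C4 with aldehyde 1, giving the orthothioester aldol adduct (4R,5R)-5-[4-(benzyloxy)phenyl]-3-{[4-(benzyloxy)phenyl](hydroxy)methyl}-4-[tris(methylsulfanyl)methyl]oxolan-2-one F1. Unmasking of the orthothioester (HgCl2, CaCO3, aqueous MeCN), equilibration of the reversible aldol centres with mild base and acid-catalysed lactonisation should funnel the material into 12, the only isomer able to close both rings, where the route is rejoined. This bypasses 8, 9 and 11 and replaces the kinetic cis delivery by thermodynamic control.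

**Step 5.** The strained ketone may be consumed by self-condensation or base-induced ring cleavage before the enolate is arylated, and a second arylation or attack on the lactone may compete. Fallback, electrophilic arylation without palladium, from 9: the lithium enolate (LiN(SiMe3)2, THF, −78 °C) is treated with the diaryliodonium salt bis[4-(benzyloxy)phenyl]iodonium 4-methylbenzenesulfonate F2 (made in one pot from 1-(benzyloxy)-4-iodobenzene and benzyl phenyl ether with mCPBA and TsOH). After the same DBU equilibration the route is rejoined at 11.

**Step 6.** Migration of the ring-fusion carbon C3 instead of C7 would give the regioisomeric lactone, and the peracid may attack the electron-rich rings. Fallback, photochemical ring expansion from 11: irradiation in MeOH (λ about 350 nm) cleaves the C6–C7 bond on the benzylic side and the oxacarbene is trapped by the solvent, giving the cyclic acetal 4,8-bis[4-(benzyloxy)phenyl]-6-methoxy-3,7-dioxabicyclo[3.3.0]octan-2-one F3. Oxidation of the acetal (CrO3/H2SO4, acetone) returns to 12. Here regiochemistry follows radical stability and not migratory aptitude; decarbonylation is the competing process.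

**Step 8.** Addition to both lactones may occur, since only stoichiometry, the mildness of the magnesium reagent and a modest electronic deactivation separate the first addition from the second; opening of the magnesium hemiketal to a keto alkoxide, or enolisation with β-elimination of the other lactone, are further risks. Fallback, a reordering that avoids any symmetric intermediate, setting out from ketal lactone 8: aryllithium 18 (from 14 and n-BuLi, THF, −78 °C) adds to the only lactone to give the lactol 2-[2,4-bis(benzyloxy)phenyl]-4-[4-(benzyloxy)phenyl]-6,6-diethoxy-3-oxabicyclo[3.2.0]heptan-2-ol F4. Et3SiH/BF3·OEt2 at −78 °C then delivers hydride to the convex face and gives (1S,2R,4R,5R)-2-[2,4-bis(benzyloxy)phenyl]-4-[4-(benzyloxy)phenyl]-6,6-diethoxy-3-oxabicyclo[3.2.0]heptane F5; the doubly donor-stabilised benzylic lactol should ionise far faster than the cyclobutanone ketal, whose oxocarbenium ion would place an sp2 carbon in the four-membered ring. Dilute aqueous acid frees the cyclobutanone (1S,2R,4R,5R)-2-[2,4-bis(benzyloxy)phenyl]-4-[4-(benzyloxy)phenyl]-3-oxabicyclo[3.2.0]heptan-6-one F6, arylation with 10 as in step 5 gives (1S,2R,4R,5R,7R)-2-[2,4-bis(benzyloxy)phenyl]-4,7-bis[4-(benzyloxy)phenyl]-3-oxabicyclo[3.2.0]heptan-6-one F7, and Baeyer–Villiger oxidation (mCPBA, NaHCO3) rejoins the route at 17. The price is that C5 is set early and must survive the acidic ketal hydrolysis.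

**Step 10.** A second addition to the liberated ketone, or enolisation toward C3 followed by β-elimination of the ring oxygen, may compete. Fallback from 17: opening with Me2AlN(OMe)Me (from AlMe3 and MeNH(OMe)·HCl, CH2Cl2, 0 °C) gives the hydroxy Weinreb amide (2R,3R,4R,5R)-5-[2,4-bis(benzyloxy)phenyl]-2-[4-(benzyloxy)phenyl]-4-{(R)-[4-(benzyloxy)phenyl](hydroxy)methyl}-N-methoxy-N-methyloxolane-3-carboxamide F8. Excess 18 at −78 °C then gives 19 through a chelated tetrahedral intermediate that cannot add twice.

## Further compounds

F1 | step 3 | (4R,5R)-5-[4-(benzyloxy)phenyl]-3-{[4-(benzyloxy)phenyl](hydroxy)methyl}-4-[tris(methylsulfanyl)methyl]oxolan-2-one (epimers at C3 and the carbinol carbon) | CSC(SC)(SC)[C@@H]1C(C(O)c2ccc(OCc3ccccc3)cc2)C(=O)O[C@H]1c4ccc(OCc5ccccc5)cc4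
F2 | step 5 | bis[4-(benzyloxy)phenyl]iodonium 4-methylbenzenesulfonate | Cc1ccc(cc1)S(=O)(=O)[O-].c1ccc(COc2ccc([I+]c3ccc(OCc4ccccc4)cc3)cc2)cc1
F3 | step 6 | 4,8-bis[4-(benzyloxy)phenyl]-6-methoxy-3,7-dioxabicyclo[3.3.0]octan-2-one (both acetal epimers) | COC3[C@@H]1[C@H]([C@@H](O3)c4ccc(OCc5ccccc5)cc4)C(=O)O[C@H]1c6ccc(OCc7ccccc7)cc6
F4 | step 8 | (1S,4R,5R)-2-[2,4-bis(benzyloxy)phenyl]-4-[4-(benzyloxy)phenyl]-6,6-diethoxy-3-oxabicyclo[3.2.0]heptan-2-ol (C2 epimers) | CCOC3(OCC)[C@@H]1[C@H](C3)C(O)(c4ccc(OCc5ccccc5)cc4OCc4ccccc4)O[C@H]1c6ccc(OCc7ccccc7)cc6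
F5 | step 8 | (1S,2R,4R,5R)-2-[2,4-bis(benzyloxy)phenyl]-4-[4-(benzyloxy)phenyl]-6,6-diethoxy-3-oxabicyclo[3.2.0]heptane | CCOC3(OCC)[C@@H]1[C@H](C3)[C@H](c4ccc(OCc5ccccc5)cc4OCc4ccccc4)O[C@H]1c6ccc(OCc7ccccc7)cc6
F6 | step 8 | (1S,2R,4R,5R)-2-[2,4-bis(benzyloxy)phenyl]-4-[4-(benzyloxy)phenyl]-3-oxabicyclo[3.2.0]heptan-6-one | O=C3[C@@H]1[C@H](C3)[C@H](c4ccc(OCc5ccccc5)cc4OCc4ccccc4)O[C@H]1c6ccc(OCc7ccccc7)cc6
F7 | step 8 | (1S,2R,4R,5R,7R)-2-[2,4-bis(benzyloxy)phenyl]-4,7-bis[4-(benzyloxy)phenyl]-3-oxabicyclo[3.2.0]heptan-6-one | O=C3[C@@H]1[C@H]([C@@H]3c8ccc(OCc9ccccc9)cc8)[C@H](c4ccc(OCc5ccccc5)cc4OCc4ccccc4)O[C@H]1c6ccc(OCc7ccccc7)cc6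
F8 | step 10 | (2R,3R,4R,5R)-5-[2,4-bis(benzyloxy)phenyl]-2-[4-(benzyloxy)phenyl]-4-{(R)-[4-(benzyloxy)phenyl](hydroxy)methyl}-N-methoxy-N-methyloxolane-3-carboxamide | CON(C)C(=O)[C@@H]1[C@H]([C@@H](O)c4ccc(OCc5ccccc5)cc4)[C@H](c4ccc(OCc5ccccc5)cc4OCc4ccccc4)O[C@H]1c6ccc(OCc7ccccc7)cc6
A1 | alternative 1 | (E)-3-(4-hydroxyphenyl)prop-2-enoic acid | OC(=O)/C=C/c1ccc(O)cc1
A2 | alternative 1 | (1R,2R,5R,6R)-2,6-bis(4-hydroxyphenyl)-3,7-dioxabicyclo[3.3.0]octane-4,8-dione | O=C3[C@@H]1[C@H]([C@@H](O3)c4ccc(O)cc4)C(=O)O[C@H]1c1ccc(O)cc1
A3 | alternative 2 | [(2R,3R,4R)-2-[4-(benzyloxy)phenyl]-4-{(R)-[4-(benzyloxy)phenyl][(tert-butyldimethylsilyl)oxy]methyl}-5-ethoxyoxolan-3-yl][2,4-bis(benzyloxy)phenyl]methanone (either C5 epimer) | O=C(c1ccc(OCc2ccccc2)cc1OCc1ccccc1)[C@@H]1[C@H]([C@@H](O[Si](C)(C)C(C)(C)C)c2ccc(OCc3ccccc3)cc2)C(OCC)O[C@H]1c1ccc(OCc2ccccc2)cc1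
A4 | alternative 3 | 1,4-bis[2,4-bis(benzyloxy)phenyl]butane-1,4-dione | O=C(CCC(=O)c1ccc(OCc2ccccc2)cc1OCc1ccccc1)c1ccc(OCc2ccccc2)cc1OCc1ccccc1
A5 | alternative 3 | 4-(benzyloxy)benzaldehyde | O=Cc1ccc(OCc2ccccc2)cc1
A6 | alternative 3 | (1R,2R,3R,4R)-2,3-bis[2,4-bis(benzyloxy)benzoyl]-1,4-bis[4-(benzyloxy)phenyl]butane-1,4-diol | O=C(c1ccc(OCc2ccccc2)cc1OCc1ccccc1)[C@@H]([C@@H](O)c1ccc(OCc2ccccc2)cc1)[C@H]([C@@H](O)c1ccc(OCc2ccccc2)cc1)C(=O)c1ccc(OCc2ccccc2)cc1OCc1ccccc1
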